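The side chain is disconnected at C11–C12 and at C15–O, which exposes C12–C16 as one molecule of isoprene held between an exocyclic C11 radical site and an isobutyrate oxygen. One electrolysis decarboxylates an acetic acid residue on C9 of ring B, adds the C11 radical to isoprene and, after radical–polar crossover, caps C15 with isobutyrate, so the carbon chain and the allylic ester arrive together. The feature exploited is this E-C13=C14 isoprene unit bearing its oxygen at C15, next to a C7=C8–C17 carboxyl on ring B that can stay masked. The precursor is the sclareolide-derived 13,14,15,16-tetranorlabd-7-ene-12,17-dioic acid carrying C17 as its 2-(trimethylsilyl)ethyl ester and C12 as the free acid.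

Key step: step 7

Remark: labdane numbering is used throughout; the key-step acid is a 13,14,15,16-tetranorlabdane (C16 homodrimane) whose own carboxyl carbon leaves as CO2, so C12–C16 of the target all come from isoprene; every compound keeps the trans-decalin configuration of 1 (5α-H, 9α-H, 10β-CH3; 5S,9R,10S in the target).

Step 1
Reactants: 1 (+)-sclareolide
Product: 3 methyl 8α-hydroxy-13,14,15,16-tetranorlabdan-12-oate, via potassium carboxylate 2 (not isolated)
Conditions: KOH, MeOH/H2O, reflux; evaporate; then MeI, DMF, rt
Reagents that add atoms: potassium hydroxide [K+].[OH-]; iodomethane CI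
Why: Lactone saponification followed by SN2 O-methylation of the potassium carboxylate (carboxylate alkylation) opens the ring without touching the C8–O bond, so all four stereocentres of 1 are kept and the hindered tertiary hydroxyl is not methylated.

Step 2
Reactants: 3 methyl 8α-hydroxy-13,14,15,16-tetranorlabdan-12-oate
Product: 4 methyl 13,14,15,16-tetranorlabd-8(17)-en-12-oate
Conditions: SOCl2, pyridine, CH2Cl2, −78 °C
Reagents that add atoms: none
Why: Dehydration through the chlorosulfite (E2-type elimination with pyridine) should favour the exocyclic alkene because the equatorial 8α leaving group has no antiperiplanar ring hydrogen while the freely rotating C17 methyl group always offers one; ring-alkene isomers are carried on and removed after step 3 as polar seco-dicarbonyl compounds.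

Step 3
Reactants: 4 methyl 13,14,15,16-tetranorlabd-8(17)-en-12-oate
Product: 6 methyl 8-oxo-13,14,15,16,17-pentanorlabdan-12-oate, via secondary ozonide 5 (not isolated)
Conditions: O3, CH2Cl2, −78 °C; then PPh3, −78 °C to rt
Reagents that add atoms: ozone [O-][O+]=O
Why: Ozonolysis of the 1,1-disubstituted alkene with reductive work-up (Criegee mechanism, phosphine reduction of the ozonide) excises C17 as formaldehyde and leaves the C8 ketone, and under these cold neutral conditions C9, now alpha to the ketone, keeps its equatorial side chain, which is also the more stable epimer.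

Step 4
Reactants: 6 methyl 8-oxo-13,14,15,16,17-pentanorlabdan-12-oate
Product: 8 methyl 8-(trifluoromethanesulfonyloxy)-13,14,15,16,17-pentanorlabd-7-en-12-oate, via potassium enolate 7 (not isolated)
Conditions: KN(SiMe3)2, THF, −78 °C; then 2-[N,N-bis(trifluoromethanesulfonyl)amino]-5-chloropyridine, −78 °C
Reagents that add atoms: 2-[N,N-bis(trifluoromethanesulfonyl)amino]-5-chloropyridine FC(F)(F)S(=O)(=O)N(c1ccc(Cl)cn1)S(=O)(=O)C(F)(F)F
Why: Kinetic enolisation of the 2-substituted cyclohexanone at the C7 methylene (the ketone is far more acidic than the ester alpha-CH2, and the tertiary C9–H beside the quaternary C10 is shielded) followed by O-sulfonylation at −78 °C fixes the C7=C8 double bond as the enol triflate before the enolate can acylate on the neighbouring ester, and leaves C9 unepimerised.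

Step 5
Reactants: 8 methyl 8-(trifluoromethanesulfonyloxy)-13,14,15,16,17-pentanorlabd-7-en-12-oate; 9 2-(trimethylsilyl)ethanol
Product: 10 12-methyl 17-[2-(trimethylsilyl)ethyl] 13,14,15,16-tetranorlabd-7-ene-12,17-dioate
Conditions: Pd(OAc)2, PPh3, CO (1 atm), Et3N, 9 (5 equiv), DMF, 60 °C
Reagents that add atoms: carbon monoxide [C-]#[O+]
Why: Palladium-catalysed alkoxycarbonylation of an enol triflate (oxidative addition to zerovalent palladium, CO insertion, alcoholysis of the acylpalladium by 9) re-installs C17 directly as the conjugated silylethyl ester with the alkene locked at C7=C8, the saturated methyl ester being a spectator.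

Step 6
Reactants: 10 12-methyl 17-[2-(trimethylsilyl)ethyl] 13,14,15,16-tetranorlabd-7-ene-12,17-dioate
Product: 11 13,14,15,16-tetranorlabd-7-ene-12,17-dioic acid 17-[2-(trimethylsilyl)ethyl] ester (C12 free acid)
Conditions: LiOH·H2O (1.5 equiv), THF/H2O, 0 °C to rt; dilute HCl work-up
Reagents that add atoms: lithium hydroxide [Li+].[OH-]
Why: Chemoselective saponification, since hydroxide attacks the saturated methyl ester much faster than the C17 ester, which is conjugated, flanked by C9 and carries the bulkier alkoxy group; methanol is left out so that the silylethyl ester cannot transesterify.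

Step 7
Reactants: 11 13,14,15,16-tetranorlabd-7-ene-12,17-dioic acid 17-[2-(trimethylsilyl)ethyl] ester; 12 isoprene; 13 isobutyric acid
Product: 15 2-(trimethylsilyl)ethyl (13E)-15-(2-methylpropanoyloxy)labda-7,13-dien-17-oate, via tertiary isobutyrate 14 (not isolated)
Conditions: (a) undivided cell, Pt anode, Pt cathode, constant current, Et3N (2 equiv), nBu4NPF6, 12 (40 equiv), 13 (12 equiv), CH2Cl2, 0 °C, until 11 is consumed; (b) silica plug, then PdCl2(MeCN)2 (5 mol%), THF, rt
Reagents that add atoms: none
Why: Proposed new method: Kolbe-type one-electron oxidation of the carboxylate of 11 at platinum releases CO2 and the primary exocyclic C11 radical, which the large excess of isoprene should capture at its own C1 methylene (the terminus next to the methyl-bearing carbon) faster than it dimerises or rearranges, forming C11–C12 and an allyl radical over C13–C15 that is born in the reaction layer and is oxidised at the same anode, far below the working potential, to the allyl cation (radical–polar crossover); isobutyrate, the only nucleophile supplied, then forms the C15–O bond. The closest known reaction type is Kolbe electrolysis of simple alkanoates in the presence of 1,3-dienes, where alkyl addition is followed by dimerisation or by Hofer–Moest-type oxidation and capture by the same carboxylate; new here is the cross-assembly of a complex acid, a diene and a second acid as oxygen nucleophile. No ring is closed and no stereocentre is created: C5, C9 and C10 are spectators because the radical sits outside the ring, and the conjugated C17 ester deactivates C7=C8 toward the allyl cation. The step needs attack at C1 of isoprene, favoured by the larger frontier-orbital coefficient there and by the more substituted allyl radical it gives, and E geometry at C13=C14, which the s-trans ground-state conformation of isoprene should imprint on an allyl radical and cation that keep their configuration until capture. Capture at the tertiary terminus C13 cannot be excluded, so the co-formed ester 14 is converged onto 15 in stage (b) by the cyclisation-induced [3,3] transposition of allylic esters catalysed by divalent palladium, which is known for tertiary vinyl carbinol esters and should not act on the trisubstituted alkene of 15. Isobutyrate is oxidised alongside 11 but gives only volatile or small by-products, which is why it is used in excess; 13Z and regioisomeric esters are to be removed on AgNO3-impregnated silica.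

Step 8
Reactants: 15 2-(trimethylsilyl)ethyl (13E)-15-(2-methylpropanoyloxy)labda-7,13-dien-17-oate
Product: 16 (5S,9R,10S,13E)-15-(2-methylpropanoyloxy)labda-7,13-dien-17-oic acid (CNP0191003.1)
Conditions: Bu4NF (1 M in THF), THF, 0 °C to rt; aq. NH4Cl work-up
Reagents that add atoms: none
Why: Fluoride attacks silicon and the ester fragments by beta-elimination to ethene, Me3SiF and the carboxylate (fluoride-induced silylethyl ester cleavage), a path that does not depend on the hindered C17 carbonyl and should leave the primary allylic isobutyrate, the E alkene and the three stereocentres untouched.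

Compound list
1 | (+)-sclareolide | O=C3C[C@H]1[C@](C)(O3)CC[C@H]2C(C)(C)CCC[C@]12C | starting material
2 | potassium 8α-hydroxy-13,14,15,16-tetranorlabdan-12-oate | [K+].[O-]C(=O)C[C@H]1[C@](C)(O)CC[C@H]2C(C)(C)CCC[C@]12C | intermediate
3 | methyl 8α-hydroxy-13,14,15,16-tetranorlabdan-12-oate | COC(=O)C[C@H]1[C@](C)(O)CC[C@H]2C(C)(C)CCC[C@]12C | intermediate
4 | methyl 13,14,15,16-tetranorlabd-8(17)-en-12-oate | COC(=O)C[C@H]1C(=C)CC[C@H]2C(C)(C)CCC[C@]12C | intermediate
5 | secondary ozonide of 4 (1,2,4-trioxolane spiro-fused at C8, either C8 epimer) | COC(=O)C[C@H]1C3(OOCO3)CC[C@H]2C(C)(C)CCC[C@]12C | intermediate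
6 | methyl 8-oxo-13,14,15,16,17-pentanorlabdan-12-oate | COC(=O)C[C@H]1C(=O)CC[C@H]2C(C)(C)CCC[C@]12C | intermediate
7 | potassium 7-en-8-olate of 6 | [K+].COC(=O)C[C@H]1C([O-])=CC[C@H]2C(C)(C)CCC[C@]12C | intermediate
8 | methyl 8-(trifluoromethanesulfonyloxy)-13,14,15,16,17-pentanorlabd-7-en-12-oate | COC(=O)C[C@H]1C(OS(=O)(=O)C(F)(F)F)=CC[C@H]2C(C)(C)CCC[C@]12C | intermediate
9 | 2-(trimethylsilyl)ethanol | C[Si](C)(C)CCO | starting material
10 | 12-methyl 17-[2-(trimethylsilyl)ethyl] 13,14,15,16-tetranorlabd-7-ene-12,17-dioate | COC(=O)C[C@H]1C(C(=O)OCC[Si](C)(C)C)=CC[C@H]2C(C)(C)CCC[C@]12C | intermediate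
11 | 13,14,15,16-tetranorlabd-7-ene-12,17-dioic acid 17-[2-(trimethylsilyl)ethyl] ester (C12 free acid) | OC(=O)C[C@H]1C(C(=O)OCC[Si](C)(C)C)=CC[C@H]2C(C)(C)CCC[C@]12C | intermediate
12 | isoprene (2-methylbuta-1,3-diene) | CC(=C)C=C | starting material
13 | isobutyric acid (2-methylpropanoic acid) | CC(C)C(=O)O | starting material
14 | 2-(trimethylsilyl)ethyl 13-(2-methylpropanoyloxy)labda-7,14-dien-17-oate (both C13 epimers) | C=CC(C)(OC(=O)C(C)C)CC[C@H]1C(C(=O)OCC[Si](C)(C)C)=CC[C@H]2C(C)(C)CCC[C@]12C | intermediate
15 | 2-(trimethylsilyl)ethyl (13E)-15-(2-methylpropanoyloxy)labda-7,13-dien-17-oate | C/C(=C\COC(=O)C(C)C)CC[C@H]1C(C(=O)OCC[Si](C)(C)C)=CC[C@H]2C(C)(C)CCC[C@]12C | intermediate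
16 | (5S,9R,10S,13E)-15-(2-methylpropanoyloxy)labda-7,13-dien-17-oic acid | C/C(=C\COC(=O)C(C)C)CC[C@H]1C(C(=O)O)=CC[C@H]2C(C)(C)CCC[C@]12C | target

Total step count: 8. Longest linear sequence: 8 steps (1 to 16).

Steps most likely to fail

Step 7 (proposed new method). The radical and cation intermediates may partition badly: radical–radical coupling, telomerisation with isoprene, attack at the other diene terminus, or 6-endo radical closure onto C7. Isobutyrate may also consume most of the charge before 11 is converted. Only the fraction captured directly at C15 is expected to be cleanly E; the part passing through 14 may be delivered as an E/Z mixture. The fallback uses known chemistry and keeps the carboxyl carbon as C12 instead of expelling it. It sets out from 11: BH3·SMe2 in THF at 0 °C should reduce the free acid in the presence of the conjugated ester to 2-(trimethylsilyl)ethyl 12-hydroxy-13,14,15,16-tetranorlabd-7-en-17-oate F1. An Appel reaction (I2, PPh3, imidazole) gives 2-(trimethylsilyl)ethyl 12-iodo-13,14,15,16-tetranorlabd-7-en-17-oate F2. Insertion of activated Zn dust in dimethylacetamide gives the alkylzinc iodide F3. Negishi coupling with Pd(PPh3)4 and (E)-3-iodobut-2-en-1-yl 2-methylpropanoate F4 then forms C12–C13 with retention of alkene geometry and comes back to the route at 15. F4 is made from the known (E)-3-iodobut-2-en-1-ol, C/C(I)=C\CO, with isobutyryl chloride and pyridine.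

Step 2. Elimination may run into the ring toward C7 or C9 through a cationic pathway, or the C8 cation may be recaptured by the ester carbonyl and return 1. The fallback keeps C17 and oxidises it instead of excising and replacing it. It sets out from 3: the ring alkene methyl 13,14,15,16-tetranorlabd-7-en-12-oate F5 that such an elimination delivers is separated from the 8(9)-ene on AgNO3-impregnated silica. SeO2 in refluxing dioxane (Riley allylic oxidation of the C17 methyl group) takes it to methyl 17-oxo-13,14,15,16-tetranorlabd-7-en-12-oate F6. Pinnick oxidation (NaClO2, NaH2PO4, 2-methyl-2-butene) gives 12-methyl hydrogen 13,14,15,16-tetranorlabd-7-ene-12,17-dioate F7. Steglich esterification with 9 comes back to the route at 10, bypassing steps 3 to 5.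

Step 8. Basic fluoride may cleave or transpose the allylic isobutyrate while the silylethyl ester is being removed. The fallback is global deprotection followed by selective re-acylation. It sets out from 15: Bu4NF followed by aqueous LiOH removes both esters to give (13E)-15-hydroxylabda-7,13-dien-17-oic acid F8. Isobutyric anhydride, pyridine and catalytic 4-dimethylaminopyridine acylate the primary allylic alcohol and, transiently, the carboxyl, giving the mixed anhydride F9. Aqueous pyridine work-up should hydrolyse F9 at its unhindered isobutyryl carbonyl, which frees the C17 acid and comes back to the route at 16.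

Further compounds
F1 | step 7 | 2-(trimethylsilyl)ethyl 12-hydroxy-13,14,15,16-tetranorlabd-7-en-17-oate | OCC[C@H]1C(C(=O)OCC[Si](C)(C)C)=CC[C@H]2C(C)(C)CCC[C@]12C
F2 | step 7 | 2-(trimethylsilyl)ethyl 12-iodo-13,14,15,16-tetranorlabd-7-en-17-oate | ICC[C@H]1C(C(=O)OCC[Si](C)(C)C)=CC[C@H]2C(C)(C)CCC[C@]12C
F3 | step 7 | alkylzinc iodide derived from F2 (C12–ZnI) | I[Zn]CC[C@H]1C(C(=O)OCC[Si](C)(C)C)=CC[C@H]2C(C)(C)CCC[C@]12C
F4 | step 7 | (E)-3-iodobut-2-en-1-yl 2-methylpropanoate | C/C(I)=C\COC(=O)C(C)C
F5 | step 2 | methyl 13,14,15,16-tetranorlabd-7-en-12-oate | COC(=O)C[C@H]1C(C)=CC[C@H]2C(C)(C)CCC[C@]12C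
F6 | step 2 | methyl 17-oxo-13,14,15,16-tetranorlabd-7-en-12-oate | COC(=O)C[C@H]1C(C=O)=CC[C@H]2C(C)(C)CCC[C@]12C
F7 | step 2 | 12-methyl hydrogen 13,14,15,16-tetranorlabd-7-ene-12,17-dioate (C17 free acid) | COC(=O)C[C@H]1C(C(=O)O)=CC[C@H]2C(C)(C)CCC[C@]12C
F8 | step 8 | (13E)-15-hydroxylabda-7,13-dien-17-oic acid | C/C(=C\CO)CC[C@H]1C(C(=O)O)=CC[C@H]2C(C)(C)CCC[C@]12C
F9 | step 8 | mixed anhydride of 16 with 2-methylpropanoic acid at C17 | C/C(=C\COC(=O)C(C)C)CC[C@H]1C(C(=O)OC(=O)C(C)C)=CC[C@H]2C(C)(C)CCC[C@]12C
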